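The earlier runs and the new flask are calculated on assumed constants; noise was put on by code.

I have decided to read these flasks through one exponent rather than through the shape of their curves, and the flasks come first.

| flask | starting material | coupling partner | time |
|---|---|---|---|
| Monday's | 0.0500 M | 0.150 M |  |
| Sunday's | 0.0300 M | 0.130 M |  |
| Wednesday's | 0.0500 M | 0.450 M |  |
| Thursday's | 0.250 M | 0.150 M | 47 min |

| run | time / min | [target] / M |
|---|---|---|
| Monday's run | 6.7 | 0.0026 |
| Monday's run | 13 | 0.0053 |
| Monday's run | 20 | 0.0082 |
| Monday's run | 27 | 0.0089 |
| Monday's run | 34 | 0.0105 |
| Monday's run | 40 | 0.0098 |
| Monday's run | 47 | 0.0108 |
| Sunday's run | 6.7 | 0.0014 |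
| Sunday's run | 13 | 0.0034 |
| Sunday's run | 20 | 0.0049 |
| Sunday's run | 27 | 0.0066 |
| Sunday's run | 34 | 0.0074 |
| Sunday's run | 40 | 0.0073 |
| Sunday's run | 47 | 0.0077 |
| Wednesday's run | 6.7 | 0.0031 |
| Wednesday's run | 13 | 0.0062 |
| Wednesday's run | 20 | 0.0086 |
| Wednesday's run | 27 | 0.0093 |
| Wednesday's run | 34 | 0.0110 |
| Wednesday's run | 40 | 0.0111 |
| Wednesday's run | 47 | 0.0120 |

(scatter of a reading: 4 × 10⁻⁴ M)

- Overall: starting material + coupling partner -> target.
- Constant volume, constant temperature.
- What is held in complexes is read along with the free species.
- "The second partner" is coupling partner.
- An order is taken over about fifteen percent of the charge, up and down.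

- order of the initial rate in [coupling partner], near the charge of the Monday's run, the rate being that where two percent of its starting material are target
- order of the initial rate in [starting material], near the charge of the Monday's run, the rate being that where two percent of its starting material are target (one fixed amount of target, the same in the runs compared)
- target in the Thursday's run at 47 min, as a share of the starting material charged

Thursday's run has the [coupling partner] of Monday's run, 0.150 M, and 5.00 times its [starting material], so the question is how target at 47 min grows with the charge of starting material while [coupling partner] is held fixed.

Here two views part. The first holds that the rate is first-order in [starting material], so that Thursday's run repeats Monday's share of 21.6%. The second points to Sunday's run, whose share of 25.7% is higher than Monday's, although its charge of both partners is smaller, and holds that the rate grows more slowly than the charge.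

My own reckoning takes the second side. I work from the last readings, at 47 min, which carry their scatter. Monday's 0.0108 M against Wednesday's 0.0120 M gives a power of 0.0959 in [coupling partner]. With that correction, Sunday's 0.0077 M against Monday's gives 0.635, and this is the yield exponent, the power of the charge of starting material by which target at that time grows while [coupling partner] is held fixed. Thursday's target then comes to 0.0300 M, which is 12.0% of its charge.

The forecast also takes the second side, with different numbers: 13% (from 8% to 21%), orders of 0.2 and 0.85, the latter “probably bending towards saturation”. Its share is higher than mine.

Thursday's run gives 11.1% of its charge, so the first view loses; near the charge of Monday's run, the initial rate has orders of 0.29 in [coupling partner] and 0.44 in [starting material].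

    starting material → intermediate (0.09060 min⁻¹)
    intermediate + coupling partner → target (3.078 M⁻¹ min⁻¹)
    intermediate → side product (0.01650 min⁻¹)
    2 starting material ⇌ idle substrate dimer, settled at all times (469.0 M⁻¹)
    target → decomposed product (0.03456 min⁻¹)

At fixed [coupling partner], the first view has its region at charges well below 0.00213 M, the inverse of the constant of the idle substrate dimer, which is smaller than Monday's 0.0500 M. Carried down from the 0.0279 M of target in Thursday's run to the charges of Sunday's run, the yield exponent and the power in [coupling partner] give 0.00714 M, and the reading of Sunday's run at 47 min is 0.0077 M.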